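**Plan**
- Retrosynthesis: the two phenols go back to methyl ethers; the macrocycle is opened at the CH2–CH2 bridge between ring B (C7) and ring C (a C=C from two formyl groups), then at the ring D–O–ring C ether; the furan is opened at O5–C5a; last, ring A is cut at C1–CH2 and C9b–C9a.
- Enabling feature: ring A carries on adjacent carbons the ethylene arm (C1), the ring B aryl (C9b) and oxygen (C4a), with the second oxygen at C3 meta to C1 and C4a. This is the pattern 3,5-dimethoxybenzyne gives when a carbon nucleophile enters at C1 and an aryl electrophile at C9b.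
- Forward: the aryne three-component coupling attaches rings B and D to ring A; demethylation and fluoride displacement close the furan; ring C is joined by Pd-catalysed etherification at the ring D chloride; nitrile and acetal become two aldehydes; McMurry coupling closes the 18-membered ring; hydrogenation and demethylation finish.
- Stereochemistry: the target has no stereocentre; the only stereo element on the way, the geometry of the macrocyclic alkene, is erased by hydrogenation.

Key step: step 2

Assumption: locants follow the dibenzofuran numbering of the natural product (O5; ring A = C1–C4, C4a, C9b; ring B = C5a, C6–C9, C9a), also in compound names; the alkene of step 8 is drawn Z, the geometry expected to be favoured in the ring, and an E isomer would be carried on in the same way.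

**Step 1**
Reactants: 1 4-chlorophenethyl bromide [1-(2-bromoethyl)-4-chlorobenzene]
Product: 2 2-(4-chlorophenyl)ethylmagnesium bromide (titrated THF solution, used directly)
Conditions: Mg turnings, I2 (cat.), THF, 25–35 °C, slow addition of 1
Reagents that add atoms: magnesium, [Mg]
Why: Grignard formation by insertion of magnesium into the primary alkyl C–Br bond, which is far more reactive towards the metal than the aryl C–Cl bond, so the ring D chloride is kept for step 6.

**Step 2**
Reactants: 3 1-fluoro-3,5-dimethoxybenzene; 2 2-(4-chlorophenyl)ethylmagnesium bromide; 4 3-fluoro-4-iodobenzonitrile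
Product: 9 4-{2-[2-(4-chlorophenyl)ethyl]-4,6-dimethoxyphenyl}-3-fluorobenzonitrile, via 2-fluoro-4,6-dimethoxyphenyllithium 5 (not isolated), via 3,5-dimethoxybenzyne 6 (not isolated), via arylmagnesium bromide 7 (not isolated), via arylzinc chloride 8 (not isolated)
Conditions: n-BuLi, THF, −78 °C; 2, −78 → 25 °C; ZnCl2, 25 °C; 4, Pd(PPh3)4 (cat.), 60 °C
Reagents that add atoms: none
Why: Fluorine and the flanking methoxy group make the C–H between them the most acidic site of 3, so n-BuLi gives aryllithium 5, which loses LiF on warming to aryne 6; the carbon of Grignard reagent 2 adds to the aryne carbon remote from the methoxy group (future C1) because the neighbouring C–OMe bond inductively stabilises the negative charge developing at the other aryne carbon (future C9b), giving arylmagnesium 7 with the metal between methoxy and the new chain. Transmetalation with ZnCl2 gives arylzinc 8, which enters a Negishi cycle (oxidative addition of zerovalent palladium into the C–I bond of 4, transmetalation, reductive elimination) and forms the C9b–C9a biaryl bond. The closest known reaction type is the carbomagnesiation of 3-alkoxyarynes generated from fluoroarenes with electrophilic capture of the resulting 2-alkoxyarylmagnesium, joined to the standard magnesium-to-zinc transmetalation and Negishi arylation of hindered arylmetals. No ring closes and no stereocentre forms. The step needs regioselective addition to the aryne, secured by the methoxy group next to the triple bond, and coupling at iodide in preference to the ring D chloride, secured by the large difference in oxidative addition rates with a triphenylphosphine catalyst; a small excess of 4 absorbs the alkylzinc left from excess 2.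

**Step 3**
Reactants: 9 4-{2-[2-(4-chlorophenyl)ethyl]-4,6-dimethoxyphenyl}-3-fluorobenzonitrile
Product: 10 4-{2-[2-(4-chlorophenyl)ethyl]-4,6-dihydroxyphenyl}-3-fluorobenzonitrile
Conditions: BBr3, CH2Cl2, −78 → 25 °C; H2O
Reagents that add atoms: none
Why: BBr3 demethylation of aryl methyl ethers (Lewis acid coordination, bromide attack at methyl) frees both ring A phenols, while nitrile, aryl fluoride and aryl chloride are inert to the reagent.

**Step 4**
Reactants: 10 4-{2-[2-(4-chlorophenyl)ethyl]-4,6-dihydroxyphenyl}-3-fluorobenzonitrile
Product: 12 1-[2-(4-chlorophenyl)ethyl]-3-methoxydibenzofuran-7-carbonitrile, via hydroxydibenzofuran nitrile 11 (not isolated)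
Conditions: K2CO3, NMP, 140 °C; then MeI, 25 °C
Reagents that add atoms: iodomethane, CI
Why: Intramolecular nucleophilic aromatic substitution, in which the C4a phenoxide displaces the ortho fluoride of ring B (helped inductively by the meta nitrile) to close the five-membered furan, is followed in the same flask by Williamson methylation of the C3 phenoxide, which is para to the biaryl bond and cannot cyclise.

**Step 5**
Reactants: 13 isovanillin (3-hydroxy-4-methoxybenzaldehyde)
Product: 14 5-(1,3-dioxolan-2-yl)-2-methoxyphenol
Conditions: HOCH2CH2OH, TsOH (cat.), toluene, reflux, Dean–Stark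
Reagents that add atoms: ethylene glycol, OCCO
Why: Acid-catalysed acetalisation with azeotropic removal of water turns isovanillin into an electron-rich phenol whose masked aldehyde is stable to the base of step 6 and the hydride of step 7.

**Step 6**
Reactants: 12 1-[2-(4-chlorophenyl)ethyl]-3-methoxydibenzofuran-7-carbonitrile; 14 5-(1,3-dioxolan-2-yl)-2-methoxyphenol
Product: 15 1-(2-{4-[5-(1,3-dioxolan-2-yl)-2-methoxyphenoxy]phenyl}ethyl)-3-methoxydibenzofuran-7-carbonitrile
Conditions: Pd(OAc)2 (cat.), tBuXPhos (cat.), K3PO4, toluene, 100 °C
Reagents that add atoms: none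
Why: Palladium-catalysed C–O cross-coupling (Buchwald–Hartwig diaryl ether synthesis), in which the bulky di-tert-butylbiarylphosphine enables oxidative addition of the unactivated aryl chloride and C–O reductive elimination with the ortho-substituted, electron-rich phenoxide, while K3PO4 leaves nitrile and acetal untouched.

**Step 7**
Reactants: 15 1-(2-{4-[5-(1,3-dioxolan-2-yl)-2-methoxyphenoxy]phenyl}ethyl)-3-methoxydibenzofuran-7-carbonitrile
Product: 17 1-{2-[4-(5-formyl-2-methoxyphenoxy)phenyl]ethyl}-3-methoxydibenzofuran-7-carbaldehyde, via aluminium aldimine 16 (not isolated)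
Conditions: i-Bu2AlH, toluene, −78 → 0 °C; then 2 M HCl, THF, 25 °C
Reagents that add atoms: water, O
Why: Partial reduction of the aryl nitrile by i-Bu2AlH stops at the N-aluminio aldimine, and the aqueous acid work-up hydrolyses both this imine and the dioxolane, so the two formyl groups appear in one operation.

**Step 8**
Reactants: 17 1-{2-[4-(5-formyl-2-methoxyphenoxy)phenyl]ethyl}-3-methoxydibenzofuran-7-carbaldehyde
Product: 19 didehydroasterelin A dimethyl ether (the target macrocycle with CH=CH between ring B C7 and ring C, both phenols as methyl ethers; Z drawn), via titanium pinacolate 18 (not isolated)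
Conditions: TiCl4, Zn, pyridine, THF, reflux; 17 added slowly (high dilution)
Reagents that add atoms: none
Why: Intramolecular McMurry coupling, in which low-valent titanium reductively couples the two aryl aldehydes to a titanium pinacolate that is deoxygenated to the alkene, is an established way to close stilbene-bridged bis(bibenzyl) macrocycles, and slow addition at high dilution favours the 18-membered ring over oligomers.

**Step 9**
Reactants: 19 didehydroasterelin A dimethyl ether
Product: 20 asterelin A dimethyl ether (methyl ethers at C3 of ring A and on ring C)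
Conditions: H2 (1 atm), Pd/C, EtOAc–THF, 25 °C
Reagents that add atoms: none
Why: Heterogeneous catalytic hydrogenation over Pd/C saturates the stilbene double bond of either geometry, and with no halide or benzyl ether left nothing else is reducible under these mild conditions.

**Step 10**
Reactants: 20 asterelin A dimethyl ether
Product: 21 asterelin A
Conditions: BBr3, CH2Cl2, −78 → 25 °C; H2O
Reagents that add atoms: none
Why: BBr3 demethylation cleaves the two aryl methyl ethers selectively, since the diaryl ether and the dibenzofuran oxygen offer no sp3 carbon for bromide attack.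

**Compound list**
1 | 4-chlorophenethyl bromide | BrCCc1ccc(Cl)cc1 | starting material
2 | 2-(4-chlorophenyl)ethylmagnesium bromide | Br[Mg]CCc1ccc(Cl)cc1 | intermediate
3 | 1-fluoro-3,5-dimethoxybenzene | COc1cc(F)cc(OC)c1 | starting material
4 | 3-fluoro-4-iodobenzonitrile | N#Cc1ccc(I)c(F)c1 | starting material
5 | 2-fluoro-4,6-dimethoxyphenyllithium (formed in the flask) | [Li]c1c(F)cc(OC)cc1OC | intermediate
6 | 3,5-dimethoxybenzyne (formed in the flask) | COC1=CC(OC)=CC#C1 | intermediate
7 | 2-[2-(4-chlorophenyl)ethyl]-4,6-dimethoxyphenylmagnesium bromide (formed in the flask) | COc1cc(OC)c([Mg]Br)c(CCc2ccc(Cl)cc2)c1 | intermediate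
8 | 2-[2-(4-chlorophenyl)ethyl]-4,6-dimethoxyphenylzinc chloride (formed in the flask) | COc1cc(OC)c([Zn]Cl)c(CCc2ccc(Cl)cc2)c1 | intermediate
9 | 4-{2-[2-(4-chlorophenyl)ethyl]-4,6-dimethoxyphenyl}-3-fluorobenzonitrile | COc1cc(OC)c(-c2ccc(C#N)cc2F)c(CCc2ccc(Cl)cc2)c1 | intermediate
10 | 4-{2-[2-(4-chlorophenyl)ethyl]-4,6-dihydroxyphenyl}-3-fluorobenzonitrile | Oc1cc(O)c(-c2ccc(C#N)cc2F)c(CCc2ccc(Cl)cc2)c1 | intermediate
11 | 1-[2-(4-chlorophenyl)ethyl]-3-hydroxydibenzofuran-7-carbonitrile (formed in the flask) | Oc1cc(CCc2ccc(Cl)cc2)c2c(c1)oc1cc(C#N)ccc12 | intermediate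
12 | 1-[2-(4-chlorophenyl)ethyl]-3-methoxydibenzofuran-7-carbonitrile | COc1cc(CCc2ccc(Cl)cc2)c2c(c1)oc1cc(C#N)ccc12 | intermediate
13 | isovanillin | COc1ccc(C=O)cc1O | starting material
14 | 5-(1,3-dioxolan-2-yl)-2-methoxyphenol | COc1ccc(C2OCCO2)cc1O | intermediate
15 | 1-(2-{4-[5-(1,3-dioxolan-2-yl)-2-methoxyphenoxy]phenyl}ethyl)-3-methoxydibenzofuran-7-carbonitrile | COc1cc(CCc2ccc(Oc3cc(C4OCCO4)ccc3OC)cc2)c2c(c1)oc1cc(C#N)ccc12 | intermediate
16 | N-(diisobutylaluminio) aldimine of 15 at C7, acetal intact (formed in the flask) | COc1cc(CCc2ccc(Oc3cc(C4OCCO4)ccc3OC)cc2)c2c(c1)oc1cc(C=N[Al](CC(C)C)CC(C)C)ccc12 | intermediate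
17 | 1-{2-[4-(5-formyl-2-methoxyphenoxy)phenyl]ethyl}-3-methoxydibenzofuran-7-carbaldehyde | COc1cc(CCc2ccc(Oc3cc(C=O)ccc3OC)cc2)c2c(c1)oc1cc(C=O)ccc12 | intermediate
18 | macrocyclic titanium pinacolate, drawn as its dichlorotitanium diolate; diastereomer mixture of no consequence (formed in the flask) | COc1cc2c3c(c1)oc1cc(ccc13)C4O[Ti](Cl)(Cl)OC4c1ccc(OC)c(c1)Oc1ccc(cc1)CC2 | intermediate
19 | (Z)-didehydroasterelin A dimethyl ether (CH=CH between ring B C7 and ring C) | COc1cc2c3c(c1)oc1cc(ccc13)/C=C\c1ccc(OC)c(c1)Oc1ccc(cc1)CC2 | intermediate
20 | asterelin A dimethyl ether | COc1cc2c3c(c1)oc1cc(ccc13)CCc1ccc(OC)c(c1)Oc1ccc(cc1)CC2 | intermediate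
21 | asterelin A | Oc1cc2c3c(c1)oc1cc(ccc13)CCc1ccc(O)c(c1)Oc1ccc(cc1)CC2 | target

**Step count**
Total steps: 10. Longest linear sequence: 9 steps (from 1 through steps 1–4 and 6–10; step 5 is a one-step side branch).

**Steps most likely to fail**

Step 2. The weak points are three processes.
- Metalation between the two methoxy groups of 3 may compete with metalation next to fluorine.
- The primary alkyl Grignard reagent may add to the aryne more slowly than arylmetal intermediates already formed.
- Transmetalation of the di-ortho-substituted arylzinc may be slow, so that protodemetalation or coupling of residual alkylzinc consumes the material.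

The fallback separates the two bond formations and reverses the polarity of the biaryl coupling. It sets out from 3 and 2: the same lithiation and carbomagnesiation are run, but arylmagnesium 7 is quenched with iodine to give 1-[2-(4-chlorophenyl)ethyl]-2-iodo-3,5-dimethoxybenzene F1, which is purified. A Suzuki–Miyaura coupling of this iodide with commercial (4-cyano-2-fluorophenyl)boronic acid [Pd(dppf)Cl2, K3PO4, dioxane–water, 90 °C] then comes back to the route at 9.

Step 8. Intermolecular coupling on the titanium surface may outrun ring closure, or the reaction may stop at the pinacol stage. The fallback closes the same C=C bond by metathesis in homogeneous solution. It sets out from 17: double Wittig methylenation (Ph3PCH3Br, KOt-Bu, THF) gives 7-ethenyl-1-{2-[4-(5-ethenyl-2-methoxyphenoxy)phenyl]ethyl}-3-methoxydibenzofuran F2. Ring-closing metathesis with the second-generation Grubbs catalyst, RuCl2(H2IMes)(PCy3)(=CHPh), in toluene at high dilution and 80 °C releases ethene and comes back to the route at 19.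

Step 6. C–O reductive elimination at palladium may be slow, so that hydrodechlorination or catalyst decay takes over. The fallback reverses the polarity of ring D and uses copper instead. It sets out from 12: Miyaura borylation of the chloride [B2pin2, Pd2(dba)3, XPhos, KOAc, dioxane, 100 °C] gives 3-methoxy-1-{2-[4-(4,4,5,5-tetramethyl-1,3,2-dioxaborolan-2-yl)phenyl]ethyl}dibenzofuran-7-carbonitrile F3. Chan–Lam coupling of this boronate with phenol 14 [Cu(OAc)2, pyridine, B(OH)3, MeCN, air, 70 °C] comes back to the route at 15.

**Further compounds**
F1 | step 2 | 1-[2-(4-chlorophenyl)ethyl]-2-iodo-3,5-dimethoxybenzene | COc1cc(OC)c(I)c(CCc2ccc(Cl)cc2)c1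
F2 | step 8 | 7-ethenyl-1-{2-[4-(5-ethenyl-2-methoxyphenoxy)phenyl]ethyl}-3-methoxydibenzofuran | COc1cc(CCc2ccc(Oc3cc(C=C)ccc3OC)cc2)c2c(c1)oc1cc(C=C)ccc12
F3 | step 6 | 3-methoxy-1-{2-[4-(4,4,5,5-tetramethyl-1,3,2-dioxaborolan-2-yl)phenyl]ethyl}dibenzofuran-7-carbonitrile | COc1cc(CCc2ccc(B3OC(C)(C)C(C)(C)O3)cc2)c2c(c1)oc1cc(C#N)ccc12
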